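**Numbering used throughout:** C1 carbinol; C2/C3 methylenes; C4 (methyl C15) and C5 epoxide carbons; C6 angelate carbon; C7/C8 lactone fusion (O on C8); C9=C10 (methyl C14 on C10); C11=C13 methylene; C12 lactone carbonyl.

**Retrosynthetic overview**
- The route rests on the contiguous C4(O,CH3)–C5(O)–C6(O) array of the ten-membered carbocycle: C5 and C6 are vicinal carbinol-level carbons, so the C5–C6 ring bond is made by reductive coupling of two aldehydes. C1–C5 with C15 is (R)-linalool with its tertiary carbinol intact.
- Target ⇐ ten-membered (5R,6S)-5,6-diol, by O6 angeloylation, O5 mesylation, fluoride-triggered closure of the 4,5-epoxide by the C4 oxygen (inversion at C5), and unmasking of C11=C13 from a Me2NCH2 group.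
- Diol ⇐ dialdehyde by SmI2 pinacol coupling at C5–C6. Dialdehyde ⇐ bis-primary TES ether ⇐ Nozaki–Hiyama–Kishi union at C1–C10 of a linalool-derived C1–C5 aldehyde with a (Z)-vinyl iodide from a D-glutamic acid butenolide; C1 is set by CBS reduction.
- Ring order: γ-lactone (chiral pool, first), ten-membered carbocycle (key step), epoxide (last).

Key step: step 21

**Remark on the chemistry:** the future C11=C13 methylene is carried through the samarium step as a dimethylaminomethyl group on the saturated lactone (a spectator change at C11 of the key-step precursor and product). SmI2 would reduce an α-methylene lactone, and a late enolate methylenation would not be compatible with the angelate.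

**Fragment C1–C5 (from linalool)**

Step 1
Reactants: 1 (R)-(−)-linalool
Product: 3 (R)-2-methylpentane-1,2,5-triol, via hydroxy dialdehyde 2 (not isolated)
Conditions: O3, CH2Cl2/MeOH, −78 °C; then NaBH4, −78 °C to rt
Reagents that add atoms: ozone, [O-][O+]=O
Why: Exhaustive ozonolysis with reductive work-up cleaves both alkenes to primary alcohols and leaves the tertiary carbinol untouched, so the C4 stereocentre is taken over unchanged from the chiral pool.

Step 2
Reactants: 3 (R)-2-methylpentane-1,2,5-triol
Product: 4 (R)-4,5-dihydroxy-4-methylpentyl pivalate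
Conditions: PivCl (1.0 equiv), pyridine, CH2Cl2, −20 °C
Reagents that add atoms: pivaloyl chloride, CC(C)(C)C(=O)Cl
Why: Selective esterification with a bulky acyl chloride at low temperature should take the unhindered primary hydroxyl (future C1) in preference to the neopentyl-type primary and the tertiary hydroxyl.

Step 3
Reactants: 4 (R)-4,5-dihydroxy-4-methylpentyl pivalate
Product: 5 (R)-4-methyl-4,5-bis(triethylsilyloxy)pentyl pivalate
Conditions: TESOTf (2.5 equiv), 2,6-lutidine, CH2Cl2, −78 to 0 °C
Reagents that add atoms: triethylsilyl triflate, CC[Si](CC)(CC)OS(=O)(=O)C(F)(F)F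
Why: Silylation with a silyl triflate and a hindered base is strong enough to cap the tertiary as well as the primary hydroxyl.

Step 4
Reactants: 5 (R)-4-methyl-4,5-bis(triethylsilyloxy)pentyl pivalate
Product: 6 (R)-4-methyl-4,5-bis(triethylsilyloxy)pentan-1-ol
Conditions: DIBAL-H, CH2Cl2, −78 °C; Rochelle salt
Reagents that add atoms: none
Why: Reductive ester cleavage by DIBAL-H removes the pivalate at low temperature while silyl ethers are inert.

Step 5
Reactants: 6 (R)-4-methyl-4,5-bis(triethylsilyloxy)pentan-1-ol
Product: 7 (R)-4-methyl-4,5-bis(triethylsilyloxy)pentanal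
Conditions: Dess–Martin periodinane, NaHCO3, CH2Cl2, 0 °C to rt
Reagents that add atoms: none
Why: Buffered Dess–Martin oxidation gives the aldehyde without loss of the TES ethers; a Swern oxidation is avoided here because it attacks primary TES ethers.

**Fragment C6–C14 (from D-glutamic acid)**

Step 6
Reactants: 8 D-glutamic acid
Product: 9 (R)-5-oxotetrahydrofuran-2-carboxylic acid
Conditions: NaNO2, aq HCl, 0 °C to rt
Reagents that add atoms: none
Why: Diazotisation with loss of N2 under participation of the α-carboxylate, then closure by the γ-carboxyl group, gives the lactone acid with overall retention (double inversion), as is established for glutamic acid.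

Step 7
Reactants: 9 (R)-5-oxotetrahydrofuran-2-carboxylic acid
Product: 10 (R)-5-(hydroxymethyl)dihydrofuran-2(3H)-one
Conditions: BH3·SMe2, THF, 0 °C to rt; MeOH
Reagents that add atoms: none
Why: Chemoselective borane reduction takes the carboxylic acid much faster than the lactone and does not touch the stereocentre.

Step 8
Reactants: 10 (R)-5-(hydroxymethyl)dihydrofuran-2(3H)-one
Product: 11 (R)-5-(benzyloxymethyl)dihydrofuran-2(3H)-one
Conditions: BnOC(=NH)CCl3, TfOH (cat.), CH2Cl2/cyclohexane, 0 °C to rt
Reagents that add atoms: benzyl 2,2,2-trichloroacetimidate, N=C(OCc1ccccc1)C(Cl)(Cl)Cl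
Why: Acid-catalysed imidate benzylation avoids the basic conditions that would open the lactone.

Step 9
Reactants: 11 (R)-5-(benzyloxymethyl)dihydrofuran-2(3H)-one
Product: 13 (R)-5-(benzyloxymethyl)furan-2(5H)-one, via alpha-phenylselanyl lactone 12 (not isolated)
Conditions: LDA, THF, −78 °C; PhSeBr; then 30% H2O2, pyridine, CH2Cl2, 0 °C to rt
Reagents that add atoms: none
Why: Enolate selenenylation followed by oxidation and syn selenoxide elimination gives the butenolide under conditions in which no base meets the acidic γ-hydrogen, so C8 is not racemised.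

Step 10
Reactants: 13 (R)-5-(benzyloxymethyl)furan-2(5H)-one
Product: 14 (4S,5R)-5-(benzyloxymethyl)-4-(hydroxymethyl)dihydrofuran-2(3H)-one
Conditions: hν (350 nm), benzophenone (cat.), degassed MeOH, rt
Reagents that add atoms: methanol, CO
Why: Benzophenone-sensitised radical conjugate addition of the hydroxymethyl radical to the butenolide β-carbon occurs anti to the C8 substituent and so sets C7 trans to C8; this introduces C6 at the alcohol oxidation level.

Step 11
Reactants: 14 (4S,5R)-5-(benzyloxymethyl)-4-(hydroxymethyl)dihydrofuran-2(3H)-one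
Product: 15 (4S,5R)-5-(benzyloxymethyl)-4-(triethylsilyloxymethyl)dihydrofuran-2(3H)-one
Conditions: TESCl, imidazole, CH2Cl2, 0 °C
Reagents that add atoms: chlorotriethylsilane, CC[Si](Cl)(CC)CC
Why: Standard silylation of the primary alcohol gives O6 the same protecting group as O5, so both can be oxidised together in step 20.

Step 12
Reactants: 15 (4S,5R)-5-(benzyloxymethyl)-4-(triethylsilyloxymethyl)dihydrofuran-2(3H)-one
Product: 16 (4S,5R)-5-(hydroxymethyl)-4-(triethylsilyloxymethyl)dihydrofuran-2(3H)-one
Conditions: H2 (1 atm), 10% Pd/C, EtOAc, rt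
Reagents that add atoms: none
Why: Hydrogenolysis of the benzyl ether is run in ethyl acetate, in which TES ethers survive Pd/C; no alkene is present at this stage.

Step 13
Reactants: 16 (4S,5R)-5-(hydroxymethyl)-4-(triethylsilyloxymethyl)dihydrofuran-2(3H)-one
Product: 17 (2R,3S)-5-oxo-3-(triethylsilyloxymethyl)tetrahydrofuran-2-carbaldehyde
Conditions: Dess–Martin periodinane, NaHCO3, CH2Cl2, 0 °C; used crude at once
Reagents that add atoms: none
Why: Buffered Dess–Martin oxidation gives the α-acyloxy aldehyde (C9) without base, so C8 is not epimerised and the TES ether is kept.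

Step 14
Reactants: 17 (2R,3S)-5-oxo-3-(triethylsilyloxymethyl)tetrahydrofuran-2-carbaldehyde; 18 ethyltriphenylphosphonium bromide
Product: 21 (4S,5R)-5-[(Z)-2-iodoprop-1-enyl]-4-(triethylsilyloxymethyl)dihydrofuran-2(3H)-one, via iodoethylphosphonium iodide 19 (not isolated), via iodoethylidene ylide 20 (not isolated)
Conditions: 18, n-BuLi, THF, rt; I2, −78 °C; NaHMDS, −78 to −20 °C; then 17, −78 °C
Reagents that add atoms: iodine, II
Why: Stork–Zhao-type Wittig olefination with the α-iodo ylide made in situ gives the (Z)-2-iodoalkene (iodine cis to C8) through the kinetically formed cis-oxaphosphetane, and the aldehyde reacts far faster than the lactone at −78 °C.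

**Union and elaboration to the dialdehyde**

Step 15
Reactants: 7 (R)-4-methyl-4,5-bis(triethylsilyloxy)pentanal; 21 (4S,5R)-5-[(Z)-2-iodoprop-1-enyl]-4-(triethylsilyloxymethyl)dihydrofuran-2(3H)-one
Product: 22 5,6-seco allylic alcohol (C1 epimers)
Conditions: CrCl2 (5 equiv), NiCl2 (2 mol %), DMSO, rt
Reagents that add atoms: none
Why: Nozaki–Hiyama–Kishi coupling forms the C1–C10 bond through an alkenylchromium(III) species with retention of the trisubstituted alkene geometry and tolerates the lactone and silyl ethers; C1 forms without control and is set in steps 16 and 17.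

Step 16
Reactants: 22 5,6-seco allylic alcohol (C1 epimers)
Product: 23 5,6-seco C1 enone
Conditions: Dess–Martin periodinane, NaHCO3, CH2Cl2, 0 °C to rt
Reagents that add atoms: none
Why: Dess–Martin oxidation converges both C1 epimers on one (Z)-enone under neutral conditions that should not isomerise the alkene.

Step 17
Reactants: 23 5,6-seco C1 enone
Product: 24 (1R)-5,6-seco allylic alcohol
Conditions: (S)-2-methyl-CBS-oxazaborolidine (0.3 equiv), catecholborane, toluene, −78 °C
Reagents that add atoms: none
Why: Corey–Bakshi–Shibata reduction is reagent-controlled: with the α-methyl alkenyl group as the large and the C2 methylene chain as the small substituent, the (S)-catalyst should deliver hydride 1,2 to give the (1R)-alcohol.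

Step 18
Reactants: 24 (1R)-5,6-seco allylic alcohol
Product: 25 (1R)-5,6-seco C1 TBS ether
Conditions: TBSOTf, 2,6-lutidine, CH2Cl2, −78 °C
Reagents that add atoms: tert-butyldimethylsilyl triflate, CC(C)(C)[Si](C)(C)OS(=O)(=O)C(F)(F)F
Why: Triflate silylation protects the hindered allylic alcohol as a TBS ether, which unlike a TES ether is inert to the Swern conditions of step 20.

Step 19
Reactants: 25 (1R)-5,6-seco C1 TBS ether
Product: 26 5,6-seco C11 Mannich base
Conditions: LDA (1.2 equiv), THF, −78 °C; Me2N=CH2 I, −78 °C to rt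
Reagents that add atoms: N,N-dimethylmethyleneiminium iodide (Eschenmoser's salt), C=[N+](C)C.[I-]
Why: Mannich alkylation of the lactone lithium enolate, anti to the C7 substituent, installs C13 as a Me2NCH2 group; this latent methylene is inert to SmI2 and is unmasked later without strong base.

Step 20
Reactants: 26 5,6-seco C11 Mannich base
Product: 27 C5,C6-dialdehyde
Conditions: (COCl)2 (6 equiv), DMSO (12 equiv), CH2Cl2, −78 to −35 °C; i-Pr2NEt, −78 to −20 °C; cold pH 7 buffer; used at once
Reagents that add atoms: none
Why: In the direct Swern oxidation of silyl ethers the chlorosulfonium reagent cleaves primary TES ethers and oxidises them to aldehydes while the tertiary TES and secondary TBS ethers stay, so both aldehydes appear in one operation; C4 has no hydrogen and the hindered base is added cold to spare C7.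

**Key step and end game**

Step 21
Reactants: 27 C5,C6-dialdehyde
Product: 28 (1R,4R,5R,6S)-threo-5,6-diol
Conditions: SmI2 (3 equiv), THF, 0 °C, 27 added by syringe pump (final about 2 mM); aq NH4Cl/Rochelle salt, 0 °C
Reagents that add atoms: none
Why: Each aldehyde takes one electron from Sm(II) to give a Sm(III)-bound ketyl, and the two ketyls (or one ketyl and the second carbonyl, followed by a second electron transfer) join at carbon to form the C5–C6 bond, the samarium diolate then being hydrolysed to the diol. The closest known reaction type is the SmI2-mediated intramolecular pinacol coupling of dialdehydes, well documented for small rings and for macrocycles and less so for ten-membered rings. The ten-membered carbocycle is closed by this head-to-head ketyl coupling, formally a 10-exo-trig attack of the C5 ketyl on the C6 carbonyl. C6 is controlled by the C7/C8 trans-lactone, the C5 ketyl arriving anti to the C7–C8 bond with the carbonyl oxygen on the C11 side (Felkin–Anh), which gives 6S; C5 is controlled relative to C6 by the two O–Sm(III) groups lying anti across a gauche ring torsion, which gives the threo (5R) diol, while the C4 centre (OSiEt3 anti to the new bond) is a second and weaker element, so C5 is the less secure of the two centres. The step needs ring closure to win over intermolecular coupling and simple reduction, which slow addition at high dilution and the turn imposed by the (Z)-C9=C10 bond and the trans lactone arms should secure, and it needs only the aldehydes to be reduced, which holds for SmI2 in THF without HMPA (lactone, amine and silyl ethers inert, C4 without hydrogen, C7 held trans to C8).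

Step 22
Reactants: 28 (1R,4R,5R,6S)-threo-5,6-diol
Product: 29 6-O-angelate
Conditions: angelic acid, 2,4,6-trichlorobenzoyl chloride, Et3N, toluene, rt; then 28, 60–70 °C (no DMAP)
Reagents that add atoms: angelic acid, C/C=C(/C)C(=O)O
Why: Yamaguchi-type esterification with the preformed mixed anhydride, run without DMAP so that the (Z)-acyl group is not isomerised, should acylate O6, which is flanked by two methine carbons, in preference to O5, which is shielded by the fully substituted C4 carrying OSiEt3.

Step 23
Reactants: 29 6-O-angelate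
Product: 30 5-O-mesylate
Conditions: MsCl, Et3N, CH2Cl2, 0 °C
Reagents that add atoms: methanesulfonyl chloride, CS(=O)(=O)Cl
Why: Mesylation through sulfene uses a small electrophile that reaches the hindered C5 hydroxyl, the only free hydroxyl left.

Step 24
Reactants: 30 5-O-mesylate
Product: 32 4,5-epoxy 1-ol Mannich base, via C4-hydroxy C5-mesylate 31 (not isolated)
Conditions: TBAF (4 equiv), THF, 0 °C to rt; aq NH4Cl
Reagents that add atoms: none
Why: Fluoride cleaves both silyl ethers and the freed tertiary C4 alkoxide displaces the neighbouring mesylate in a 3-exo-tet SN2 reaction (Williamson-type epoxide closure) with inversion at C5, which gives the (4R,5S) cis-epoxide; the C6 oxygen is acylated and cannot compete.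

Step 25
Reactants: 32 4,5-epoxy 1-ol Mannich base
Product: 34 CNP0191628.1, via trimethylammonium iodide 33 (not isolated)
Conditions: MeI (excess), THF/MeOH, rt; evaporate; NaHCO3, CH2Cl2/H2O, rt
Reagents that add atoms: none
Why: Exhaustive N-methylation and mild-base E1cB (Hofmann-type) elimination of trimethylamine from the β-ammonio lactone unveils the α-methylene lactone without touching the epoxide, the angelate or the free C1 alcohol.

**Compound list**

1 | (R)-(−)-linalool | C=C[C@](C)(O)CCC=C(C)C | starting material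
2 | (R)-2-hydroxy-2-methylpentanedial (present as its peroxidic ozonolysis precursors) | O=C[C@](C)(O)CCC=O | intermediate
3 | (R)-2-methylpentane-1,2,5-triol | OC[C@](C)(O)CCCO | intermediate
4 | (R)-4,5-dihydroxy-4-methylpentyl pivalate | CC(C)(C)C(=O)OCCC[C@@](C)(O)CO | intermediate
5 | (R)-4-methyl-4,5-bis(triethylsilyloxy)pentyl pivalate | CC(C)(C)C(=O)OCCC[C@@](C)(O[Si](CC)(CC)CC)CO[Si](CC)(CC)CC | intermediate
6 | (R)-4-methyl-4,5-bis(triethylsilyloxy)pentan-1-ol | OCCC[C@@](C)(O[Si](CC)(CC)CC)CO[Si](CC)(CC)CC | intermediate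
7 | (R)-4-methyl-4,5-bis(triethylsilyloxy)pentanal (C1–C5 and C15) | O=CCC[C@@](C)(O[Si](CC)(CC)CC)CO[Si](CC)(CC)CC | intermediate
8 | D-glutamic acid | N[C@H](CCC(=O)O)C(=O)O | starting material
9 | (R)-5-oxotetrahydrofuran-2-carboxylic acid | O=C1CC[C@H](C(=O)O)O1 | intermediate
10 | (R)-5-(hydroxymethyl)dihydrofuran-2(3H)-one | O=C1CC[C@H](CO)O1 | intermediate
11 | (R)-5-(benzyloxymethyl)dihydrofuran-2(3H)-one | O=C1CC[C@H](COCc2ccccc2)O1 | intermediate
12 | (5R)-5-(benzyloxymethyl)-3-(phenylselanyl)dihydrofuran-2(3H)-one, 3,5-trans isomer drawn | O=C1[C@@H]([Se]c2ccccc2)C[C@H](COCc2ccccc2)O1 | intermediate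
13 | (R)-5-(benzyloxymethyl)furan-2(5H)-one | O=C1C=C[C@H](COCc2ccccc2)O1 | intermediate
14 | (4S,5R)-5-(benzyloxymethyl)-4-(hydroxymethyl)dihydrofuran-2(3H)-one (trans) | O=C1C[C@@H](CO)[C@H](COCc2ccccc2)O1 | intermediate
15 | (4S,5R)-5-(benzyloxymethyl)-4-(triethylsilyloxymethyl)dihydrofuran-2(3H)-one | O=C1C[C@@H](CO[Si](CC)(CC)CC)[C@H](COCc2ccccc2)O1 | intermediate
16 | (4S,5R)-5-(hydroxymethyl)-4-(triethylsilyloxymethyl)dihydrofuran-2(3H)-one | O=C1C[C@@H](CO[Si](CC)(CC)CC)[C@H](CO)O1 | intermediate
17 | (2R,3S)-5-oxo-3-(triethylsilyloxymethyl)tetrahydrofuran-2-carbaldehyde | O=C1C[C@@H](CO[Si](CC)(CC)CC)[C@H](C=O)O1 | intermediate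
18 | ethyltriphenylphosphonium bromide | CC[P+](c1ccccc1)(c1ccccc1)c1ccccc1.[Br-] | starting material
19 | (1-iodoethyl)triphenylphosphonium iodide | CC(I)[P+](c1ccccc1)(c1ccccc1)c1ccccc1.[I-] | intermediate
20 | (1-iodoethylidene)triphenylphosphorane | CC(I)=P(c1ccccc1)(c1ccccc1)c1ccccc1 | intermediate
21 | (4S,5R)-5-[(Z)-2-iodoprop-1-enyl]-4-(triethylsilyloxymethyl)dihydrofuran-2(3H)-one (C6–C14; iodine cis to C8) | O=C1C[C@@H](CO[Si](CC)(CC)CC)[C@H](/C=C(/C)I)O1 | intermediate
22 | 5,6-seco allylic alcohol, C1 epimers: 7,8-trans γ-lactone with CH2OTES on C7 and on C8 the chain (Z)-CH=C(CH3)–CH(OH)–CH2CH2–C(CH3)(OTES)–CH2OTES, 4R | O=C1C[C@@H](CO[Si](CC)(CC)CC)[C@H](/C=C(/C)C(O)CC[C@@](C)(O[Si](CC)(CC)CC)CO[Si](CC)(CC)CC)O1 | intermediate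
23 | 5,6-seco C1 enone: as 22 with C1 ketone, 9Z, 4R | O=C1C[C@@H](CO[Si](CC)(CC)CC)[C@H](/C=C(/C)C(=O)CC[C@@](C)(O[Si](CC)(CC)CC)CO[Si](CC)(CC)CC)O1 | intermediate
24 | (1R)-5,6-seco allylic alcohol: as 22 with 1R carbinol | O=C1C[C@@H](CO[Si](CC)(CC)CC)[C@H](/C=C(/C)[C@H](O)CC[C@@](C)(O[Si](CC)(CC)CC)CO[Si](CC)(CC)CC)O1 | intermediate
25 | (1R)-5,6-seco C1 TBS ether: as 24 with C1 OTBS | O=C1C[C@@H](CO[Si](CC)(CC)CC)[C@H](/C=C(/C)[C@H](O[Si](C)(C)C(C)(C)C)CC[C@@](C)(O[Si](CC)(CC)CC)CO[Si](CC)(CC)CC)O1 | intermediate
26 | 5,6-seco C11 Mannich base: as 25 with CH2NMe2 on C11, trans to the C7 substituent | O=C1[C@H](CN(C)C)[C@@H](CO[Si](CC)(CC)CC)[C@H](/C=C(/C)[C@H](O[Si](C)(C)C(C)(C)C)CC[C@@](C)(O[Si](CC)(CC)CC)CO[Si](CC)(CC)CC)O1 | intermediate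
27 | C5,C6-dialdehyde (pinacol precursor): 7,8-trans lactone with CHO (C6) on C7 and CH2NMe2 on C11, 9Z, 1R OTBS, 4R OTES, C5 CHO | O=C1[C@H](CN(C)C)[C@@H](C=O)[C@H](/C=C(/C)[C@H](O[Si](C)(C)C(C)(C)C)CC[C@@](C)(O[Si](CC)(CC)CC)C=O)O1 | intermediate
28 | (1R,4R,5R,6S)-threo-5,6-diol: ten-membered carbocycle, 7,8-trans lactone, 9Z, C1 OTBS, C4 OTES, C11 CH2NMe2 | O=C1[C@H](CN(C)C)[C@H]2[C@H](O)[C@@H](O)[C@](C)(O[Si](CC)(CC)CC)CC[C@@H](O[Si](C)(C)C(C)(C)C)/C(C)=C\[C@@H]2O1 | intermediate
29 | 6-O-angelate of 28 (5-OH free) | O=C1[C@H](CN(C)C)[C@H]2[C@H](OC(=O)/C(C)=C\C)[C@@H](O)[C@](C)(O[Si](CC)(CC)CC)CC[C@@H](O[Si](C)(C)C(C)(C)C)/C(C)=C\[C@@H]2O1 | intermediate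
30 | 5-O-mesylate of 29 | O=C1[C@H](CN(C)C)[C@H]2[C@H](OC(=O)/C(C)=C\C)[C@@H](OS(C)(=O)=O)[C@](C)(O[Si](CC)(CC)CC)CC[C@@H](O[Si](C)(C)C(C)(C)C)/C(C)=C\[C@@H]2O1 | intermediate
31 | C4-hydroxy C5-mesylate (both silyl groups removed) | O=C1[C@H](CN(C)C)[C@H]2[C@H](OC(=O)/C(C)=C\C)[C@@H](OS(C)(=O)=O)[C@](C)(O)CC[C@@H](O)/C(C)=C\[C@@H]2O1 | intermediate
32 | (4R,5S)-4,5-epoxy 1-ol Mannich base: target skeleton with CH2NMe2 on C11 in place of the methylene | O=C1[C@H](CN(C)C)[C@H]2[C@H](OC(=O)/C(C)=C\C)[C@@H]3O[C@]3(C)CC[C@@H](O)/C(C)=C\[C@@H]2O1 | intermediate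
33 | trimethylammonium iodide of 32 | O=C1[C@H](C[N+](C)(C)C)[C@H]2[C@H](OC(=O)/C(C)=C\C)[C@@H]3O[C@]3(C)CC[C@@H](O)/C(C)=C\[C@@H]2O1.[I-] | intermediate
34 | CNP0191628.1 | C=C1C(=O)O[C@H]2/C=C(/C)[C@H](O)CC[C@@]3(C)O[C@H]3[C@@H](OC(=O)/C(C)=C\C)[C@H]12 | target

**Totals**
Total step count: 25. Longest linear sequence: 20 steps (steps 6–14, then 15–25, from D-glutamic acid).

**Steps most likely to fail**

1. Step 21. The two ketyls may pair through a samarium-bridged arrangement with both oxygens syn (or with the new bond as an anti ring torsion), which would close the ring to the diol epimeric at C5; intermolecular coupling may also compete. The fallback sets out from 27 and corrects C5 after ring closure instead of relying on the topicity of the coupling. The same SmI2 coupling would give the erythro diol F1. Acylation of O6 as in step 22 would give the 6-O-angelate F2, and Dess–Martin oxidation of the remaining C5 hydroxyl would give the C5 ketone F3. Reduction with NaBH4 in MeOH/THF at −40 °C, under non-chelating Felkin–Anh control from both flanking oxygen-bearing centres, is expected to place O5 syn to O4 and to O6. That is compound 29, where the route is rejoined.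

2. Step 22. Acylation may take place at O5 or at both oxygens, the acyl donor may isomerise from Z to E on prolonged heating, and the free C6 hydroxyl may capture the lactone carbonyl (migration of the lactone from O8 to O6) under amine and heat. The fallback sets out from 28 and selects the oxygen by nucleophile activation on tin instead of by an electrophile on the free diol. Dibutyltin oxide in MeOH at reflux, followed by evaporation, would give the 5,6-O-dibutylstannylene acetal F4. Treatment with angelic anhydride or freshly made angeloyl chloride in CH2Cl2 at 0 °C, without amine or heat, acylates the less hindered tin-bound oxygen (O6) and returns to the route at 29.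

3. Step 20. The amine base may epimerise C7 or expel the lactone oxygen from the C6 aldehyde (β-elimination), and the hindered C5 silyl ether may be cleaved only in part. The fallback sets out from 26 and separates deprotection from oxidation. PPTS in MeOH/CH2Cl2 at 0 °C removes only the two primary TES ethers to give the seco C5,C6-diol F5, which is isolated. Buffered Dess–Martin oxidation without amine base then gives 27, where the route is rejoined.

**Further compounds**
F1 | step 21 | (1R,4R,5S,6S)-erythro-5,6-diol, C5 epimer of 28 | O=C1[C@H](CN(C)C)[C@H]2[C@H](O)[C@H](O)[C@](C)(O[Si](CC)(CC)CC)CC[C@@H](O[Si](C)(C)C(C)(C)C)/C(C)=C\[C@@H]2O1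
F2 | step 21 | 6-O-angelate of F1 | O=C1[C@H](CN(C)C)[C@H]2[C@H](OC(=O)/C(C)=C\C)[C@H](O)[C@](C)(O[Si](CC)(CC)CC)CC[C@@H](O[Si](C)(C)C(C)(C)C)/C(C)=C\[C@@H]2O1
F3 | step 21 | 5-oxo 6-O-angelate | O=C1[C@H](CN(C)C)[C@H]2[C@H](OC(=O)/C(C)=C\C)C(=O)[C@](C)(O[Si](CC)(CC)CC)CC[C@@H](O[Si](C)(C)C(C)(C)C)/C(C)=C\[C@@H]2O1
F4 | step 22 | 5,6-O-dibutylstannylene acetal of 28 | O=C1[C@H](CN(C)C)[C@H]2[C@@H]3O[Sn](CCCC)(CCCC)O[C@H]3[C@](C)(O[Si](CC)(CC)CC)CC[C@@H](O[Si](C)(C)C(C)(C)C)/C(C)=C\[C@@H]2O1
F5 | step 20 | seco C5,C6-diol (26 without its two primary TES groups) | O=C1[C@H](CN(C)C)[C@@H](CO)[C@H](/C=C(/C)[C@H](O[Si](C)(C)C(C)(C)C)CC[C@@](C)(O[Si](CC)(CC)CC)CO)O1
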